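The dusk run, with the smallest charge of racemization catalyst among the earlier runs (0.99 mM), reads a closed left-hand account (left-handed product plus left-handed substrate) at its last reading: at 30.0 min, left-handed product 36% and left-handed substrate 14% sum to 50.0%, half of the charge.

| flask | left-handed substrate | right-handed substrate | partner | free catalyst | racemization catalyst | remark | time |
|---|---|---|---|---|---|---|---|
| dusk | 0.10 M | 0.10 M | 0.20 M | 5 mM | 0.99 mM | run made earlier |  |
| spring | 0.10 M | 0.10 M | 0.20 M | 5 mM | 4 mM | run made earlier |  |
| winter | 0.10 M | 0.10 M | 0.20 M | 5 mM | 13 mM | run made earlier |  |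
| summer | 0.10 M | 0.10 M | 0.26 M | 5 mM | 5 mM | run made earlier |  |
| eta | 0.10 M | 0.10 M | 0.0600 M | 2.5 mM | 5.0 mM |  | 1.0 h |
| epsilon | 0.10 M | 0.10 M | 0.120 M | 5.0 mM | 8.0 mM |  | 1.0 h |
| gamma | 0.10 M | 0.10 M | 0.200 M | 5.0 mM | 5.0 mM |  | 1.0 h |
| zeta | 0.10 M | 0.10 M | 0.400 M | 5.0 mM | 5.0 mM |  | 1.0 h |
| beta | 0.10 M | 0.10 M | 0.200 M | 2.5 mM | 15 mM |  | 1.0 h |
| theta | 0.10 M | 0.10 M | 0.600 M | 5.0 mM | 1.2 mM |  | 1.0 h |

| run | time / min | left-handed product / % | left-handed substrate / % |
|---|---|---|---|
| dusk | 2.50 | 9 | 47 |
| dusk | 5.00 | 15 | 39 |
| dusk | 8.00 | 15 | 35 |
| dusk | 15.0 | 29 | 29 |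
| dusk | 30.0 | 36 | 14 |
| spring | 2.50 | 5 | 45 |
| spring | 5.00 | 11 | 37 |
| spring | 8.00 | 15 | 33 |
| spring | 15.0 | 26 | 23 |
| spring | 30.0 | 37 | 16 |
| winter | 2.50 | 8 | 43 |
| winter | 8.00 | 19 | 32 |
| winter | 15.0 | 24 | 24 |
| winter | 20.0 | 32 | 22 |
| winter | 30.0 | 40 | 19 |
| summer | 6.00 | 20 | 33 |
| summer | 12.0 | 30 | 24 |
| summer | 20.0 | 36 | 16 |
| summer | 25.0 | 41 | 11 |
| summer | 30.0 | 42 | 13 |

(scatter of a reading: 2 percentage points)

- free catalyst is single-handed; left-handed substrate and right-handed substrate are mirror images of each other, charged as a racemate, each of them at the stated concentration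
- reactions considered so far: partner + free catalyst + left-handed substrate -> free catalyst + left-handed product; left-handed substrate + racemization catalyst <-> right-handed substrate + racemization catalyst; partner + racemization catalyst -> spent catalyst; partner + free catalyst + right-handed substrate -> free catalyst + right-handed product
- no earlier run changes the charge of free catalyst; that part of a forecast is a guess

1. the flasks by amount of left-handed product, in percent of the left-handed substrate and right-handed substrate together charged, highest first, at 1.0 h (eta / epsilon / gamma / zeta / beta / theta)
2. the same order at 12 min (eta / epsilon / gamma / zeta / beta / theta)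
3. the amount of left-handed product, in percent of the left-handed substrate and right-handed substrate together charged of the flask you put first, at 1.0 h
4. the amount of left-handed product, in percent of the left-handed substrate and right-handed substrate together charged of the flask you put last, at 1.0 h

Shares below are fractions of both substrates charged, so the left-hand account opens at 0.5.

1. Left-handed substrate is taken to fall at κ times partner times left-handed substrate. Integrated, the ln of (part of the partner charge remaining over part of the left-handed charge remaining) grows with time, and its slope is κ times the difference of the two charges.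

2. The first way uses the product peak in the dusk run. It gives κ = 0.276 M⁻¹ min⁻¹, the left-hand rate constant at 5 mM free catalyst.

3. The second way uses the substrate peak of the same dusk reading and gives 0.276 M⁻¹ min⁻¹. The two are separate peaks, but their agreement repeats the closed sum of that one reading, so κ stands as a reading with a scatter of 2 percentage points on each peak. The dusk sum at 15.0 min reads 58.0%.

4. In the winter run the two ways part. The product peak gives 0.366 M⁻¹ min⁻¹, higher than the dusk value. The substrate peak gives 0.199 M⁻¹ min⁻¹, lower. The winter account reads a surplus of 9 points over 0.5 at 30.0 min, taken here as substrate that crossed from the right-handed form. Each way cheats by ignoring that surplus, in opposite directions, so the dusk κ is kept.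

5. My own reckoning closes the account with κ. For zeta at 1.0 h this gives 49.7%, and for theta 50.0%, nearly a tie. The winter surplus, scaled by racemization catalyst and time, separates them: zeta 56.7%, theta 51.7%. For eta, κ is scaled with free catalyst, which is a guess, since no earlier run changes that charge. It gives 14.8%.

6. The forecast gives zeta > theta > gamma > beta > epsilon > eta at 1.0 h and theta > zeta > gamma > epsilon > beta > eta at 12 min, with top 58% and low 15%, on a constant of 0.27 per molar per minute. Its top stands slightly above my figure. It states: “I assume negligible right-handed product.”

    partner + free catalyst + left-handed substrate → free catalyst + left-handed product (k = 1.00 M⁻² s⁻¹)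
    left-handed substrate + racemization catalyst ⇌ right-handed substrate + racemization catalyst, rate k2*[racemization catalyst]*[left-handed substrate] forward; the back reaction follows from the equilibrium constant (k = 0.0200 M⁻¹ s⁻¹)
    partner + racemization catalyst → spent catalyst (k = 9.70 × 10⁻⁴ M⁻¹ s⁻¹)
    partner + free catalyst + right-handed substrate → free catalyst + right-handed product (k = 0.0700 M⁻² s⁻¹)

The simulation gives zeta > theta > gamma > beta > epsilon > eta at 1.0 h and theta > zeta > gamma > epsilon > beta > eta at 12 min, with zeta at 54.9% and eta at 15.4%; both orders match the forecast. Right-handed product in zeta stands at 14.4%, yet its step moves the readings of the earlier runs by 0.15 units of the scatter, root mean square. For the neighbour of zeta with 0.10 M partner, equal to the left-handed charge, the same κ reckons 31.2% left-handed product, and that flask holds 32.0%.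

The numbers in the tables come from a simulation on assumed constants.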